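The readings come from a simulation from invented constants, noise included.

At 40 h we read this flask, so before charging it we decide whether 0.800 M of reagent, equal to the starting material, and that wait are the right recipe.

in all of them: starting material 0.80 M; free catalyst 40 mM (in portions, 4); impurity 8.3 mM
- Thursday's: reagent 0.40 M; run made earlier; portions every 20 min
- Monday's: reagent 1.6 M; run made earlier; portions every 20 min
- flask: reagent 0.800 M; the portions of free catalyst follow each other after 20 min, the first at the start; time 40 h

| run | time / h | product / % | catalyst intermediate A / % |
|---|---|---|---|
| Thursday's | 2.00 | 21.1 | 1.9 |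
| Thursday's | 3.00 | 26.2 | 1.8 |
| Thursday's | 5.00 | 31.1 | 1.2 |
| Thursday's | 8.00 | 30.6 | 3.2 |
| Thursday's | 15.0 | 31.6 | 1.9 |
| Thursday's | 25.0 | 31.8 | 1.9 |
| Monday's | 1.50 | 36.5 | 1.0 |
| Monday's | 5.00 | 69.7 | 1.8 |
| Monday's | 8.00 | 73.0 | 0.8 |
| Monday's | 12.0 | 74.6 | 1.2 |
| Monday's | 20.0 | 75.1 | 0.6 |
| Monday's | 25.0 | 74.8 | 0.3 |

(readings scatter by 0.5 percentage points)



1. the product standing at 40 h, as a percentage of the starting material charged
2. the catalyst intermediate A standing at 40 h, as a percentage of the starting material charged
3. amount of product if the flask were left three thousand times as long, in percent of the starting material charged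

1. Both earlier runs levelled off short of their smaller charge. Reckoned one for one from the product, Thursday's run still holds 0.146 M of reagent at 25.0 h, and Monday's run holds 0.202 M of starting material at 25.0 h.

2. So we form [product]/([starting material][reagent]) from those last readings. It reads 3.20 M⁻¹ on Thursday's run and 2.96 M⁻¹ on Monday's, though their reagent charges differ by a factor of 4.00.

3. We call the mean of these readings the standing ratio K, 3.08 M⁻¹, and take the end of a run to be under thermodynamic control.

4. The zero of our scale is a flask with equal charges c that ends with as much product as starting material: there K·c = 2. This flask has K·c = 2.47, more than that, so we expect product to end above starting material.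

5. Setting K = x/((a−x)(b−x)), with a and b the charges and x the product, we get 0.428 M for this flask, or 53.4 % of the starting material. That is also our figure for the long wait.

6. Monday's product moved from 74.6 % at 12.0 h to 74.8 % at 25.0 h, within the scatter, so we keep the recipe and plan no longer stay.

The forecast says 53.3 % of product, 0.7 % of catalyst intermediate A and 53.5 % for the long wait, on the ground that “this looks like a true equilibrium”. Its product lies close to our 53.4 %, and for catalyst intermediate A we make no figure of our own.

The flask gives 53.0 % of product, 1.69 % of catalyst intermediate A, and 53.0 % for the long wait.

    free catalyst + impurity → spent catalyst (k = 46.7 M⁻¹ min⁻¹)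
    catalyst intermediate B ⇌ free catalyst + product (K = 0.210 M, k = 1.09 min⁻¹)
    starting material + free catalyst ⇌ catalyst intermediate A (K = 6.40 M⁻¹, k = 1.37 M⁻¹ min⁻¹)
    reagent + catalyst intermediate A ⇌ catalyst intermediate B (K = 2.47 M⁻¹, k = 0.577 M⁻¹ min⁻¹)

Our reckoning with K stood 0.40 percentage points above this flask. Now take the neighbour flask, with reagent cut to 0.20 M and the other charges as in the recipe. Reagent is the limiting reagent there, and its charge allows 25.0 % of the starting material to become product. The same equation with the same K gives x = 0.134 M, which is 16.8 % of the starting material charged. That neighbour flask gives 16.7 % of product and keeps 80.0 % as starting material.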